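**Retrosynthetic overview**
1. The γ-lactone C7–O bond is made last but one, together with the 5Z olefin and the C16 methyl, by a palladium-hydride hydrolactonization of macrocyclic 1,3-diene acid 25; C17 is equilibrated in the same pot and only a C12 silyl ether then remains.
2. The ten-membered ring comes from ring-closing enyne metathesis (C6=C7) between the alkyne on the C2 arm and the vinyl group on C8 of enyne acid 23.
3. C9, C8 and C17 come from Felkin–Anh addition of lithiated methoxyallene to the C9 aldehyde, then a Cram-chelate Ivanov aldol of propanoic acid dianion; C2 comes from Grignard opening of the ring A lactone, then CBS reduction.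
4. Ring A with C1, C10, C11 and C12 comes from one endo Diels–Alder reaction of 3-methyl-2-pyrone 2 with the chiral (Z)-ketol enone 6, which supplies the absolute configuration.
5. Ring order: cyclohexene ring A (step 3), then the ten-membered carbocycle (step 11), then the γ-lactone (step 12).

Assumption: locants follow briarane numbering (C1 quaternary carbon with C15 methyl; C2 and C9 acetoxy carbons; C5=C6 with C16 methyl; C7 lactone CH–O; C8 tertiary carbinol; C10 ring-fusion CH; C11 with C20 methyl; C12 carbinol; C13=C14; C17 with C18 methyl; C19 lactone carbonyl), which makes the target (1S,2R,5Z,7S,8S,9R,10S,11R,12R,17R); all named starting materials are taken as catalogue compounds.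

**Route**

Step 1
Reactants: 1 3-bromo-2H-pyran-2-one
Product: 2 3-methyl-2H-pyran-2-one
Conditions: MeZnCl (1.3 equiv), Pd(PPh3)4 (3 mol %), THF, 50 °C
Reagents that add atoms: methylzinc chloride, C[Zn]Cl
Why: Negishi coupling of the electron-poor C3 vinyl bromide under base-free conditions that spare the pyrone ring; no stereocentre is formed.

Step 2
Reactants: 3 (S)-2-hydroxy-3,3-dimethylbutanoic acid; 4 (Z)-1-bromoprop-1-ene
Product: 6 (2Z,5S)-5-hydroxy-6,6-dimethylhept-2-en-4-one, via (Z)-prop-1-en-1-yllithium 5 (not isolated)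
Conditions: 4, Li, Et2O, −10 °C; then 3 (0.3 equiv), THF, −78 → 0 °C; H2O work-up at 0 °C
Reagents that add atoms: none
Why: Ketone synthesis from a carboxylic acid and an organolithium (three equivalents; the gem-dialkoxide survives until work-up), with retention of the Z geometry of the configurationally stable alkenyllithium and of the (S)-carbinol.

Step 3
Reactants: 2 3-methyl-2H-pyran-2-one; 6 (2Z,5S)-5-hydroxy-6,6-dimethylhept-2-en-4-one
Product: 7 (1R,4S,7R,8S)-8-[(2S)-2-hydroxy-3,3-dimethylbutanoyl]-4,7-dimethyl-2-oxabicyclo[2.2.2]oct-5-en-3-one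
Conditions: CH2Cl2 (2 M), 13 kbar, 25 °C, 72 h
Reagents that add atoms: none
Why: Normal-demand pyrone Diels–Alder reaction with a hydrogen-bond-activated chiral α'-hydroxy enone; the O-bearing pyrone terminus bonds to the enone β-carbon, the cis acyl and methyl groups sit endo (anti to the lactone bridge) and the diene adds to the face of the s-cis ketol away from tert-butyl, which sets C1, C10, C11 and C12 in the target configuration (C12–O and C2 cis, C15/C9/C20 cis).

Step 4
Reactants: 7 (1R,4S,7R,8S)-8-[(2S)-2-hydroxy-3,3-dimethylbutanoyl]-4,7-dimethyl-2-oxabicyclo[2.2.2]oct-5-en-3-one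
Product: 8 (1R,4S,7R,8S)-8-[(1R,2S)-1,2-dihydroxy-3,3-dimethylbutyl]-4,7-dimethyl-2-oxabicyclo[2.2.2]oct-5-en-3-one
Conditions: Zn(BH4)2, Et2O, −20 °C; aq. NH4Cl
Reagents that add atoms: none
Why: Chelation-controlled ketone reduction (hydride anti to tert-butyl in the zinc chelate) turns the ketol into a 1,2-diol, a Grignard-inert masked aldehyde, without touching the lactone; the new carbinol is excised in step 5.

Step 5
Reactants: 8 (1R,4S,7R,8S)-8-[(1R,2S)-1,2-dihydroxy-3,3-dimethylbutyl]-4,7-dimethyl-2-oxabicyclo[2.2.2]oct-5-en-3-one; 9 (4-bromobut-1-yn-1-yl)trimethylsilane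
Product: 12 (1S,2S,5R,6R)-5-hydroxy-2,6-dimethyl-2-[5-(trimethylsilyl)pent-4-ynoyl]cyclohex-3-ene-1-carbaldehyde, via Grignard reagent 10 (not isolated), via keto triol 11 (not isolated)
Conditions: 9, Mg, THF, 23 °C; 8 (0.28 equiv), THF, −40 → 23 °C; aq. NH4Cl; then NaIO4, THF/H2O (pH 7), 0 → 23 °C
Reagents that add atoms: none
Why: Grignard addition to the strained bridged lactone stops at the C2 ketone because the bridged hemiketal alkoxide persists until work-up (the diol alkoxides are spectators), and periodate glycol cleavage then excises the auxiliary as pivalaldehyde and unveils the C9 aldehyde at neutral pH without epimerising C10.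

Step 6
Reactants: 12 (1S,2S,5R,6R)-5-hydroxy-2,6-dimethyl-2-[5-(trimethylsilyl)pent-4-ynoyl]cyclohex-3-ene-1-carbaldehyde
Product: 13 (1S,2S,5R,6R)-5-[(tert-butyldimethylsilyl)oxy]-2,6-dimethyl-2-[5-(trimethylsilyl)pent-4-ynoyl]cyclohex-3-ene-1-carbaldehyde
Conditions: TBSOTf, 2,6-lutidine, CH2Cl2, −78 °C
Reagents that add atoms: tert-butyldimethylsilyl triflate, CC(C)(C)[Si](C)(C)OS(=O)(=O)C(F)(F)F
Why: Silyl ether formation at the only hydroxyl (C12) marks the one secondary oxygen that must stay unacetylated; low temperature and a hindered base avoid enolisation of the aldehyde.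

Step 7
Reactants: 13 (1S,2S,5R,6R)-5-[(tert-butyldimethylsilyl)oxy]-2,6-dimethyl-2-[5-(trimethylsilyl)pent-4-ynoyl]cyclohex-3-ene-1-carbaldehyde; 14 methoxyallene
Product: 17 hydroxy enone: 13 in which CHO has become (R)-CH(OH)–C(=O)–CH=CH2 (C9 carbinol; C8 ketone; C7 vinyl), via 1-lithio-1-methoxyallene 15 (not isolated), via allenyl carbinol 16 (not isolated)
Conditions: 14, n-BuLi, THF, −40 °C; 13, −78 °C; then 1 M HCl, THF, 0 °C
Reagents that add atoms: water, O
Why: 1,2-Addition of lithiated methoxyallene (an acryloyl anion equivalent) to the aldehyde, which outcompetes the hindered C2 ketone, proceeds under Felkin–Anh control (quaternary C1 anti to the nucleophile) to set 9R, and enol ether hydrolysis releases the α-hydroxy vinyl ketone.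

Step 8
Reactants: 17 hydroxy enone; 18 propanoic acid
Product: 20 dihydroxy acid: 17 in which the C8 ketone has become C(OH)(CH=CH2)–CH(CH3)–CO2H (C8 as in the target; C17 S), via dilithium enediolate 19 (not isolated)
Conditions: 18, LiN(i-Pr)2 (2 equiv per acid), THF, 0 °C; 17 (0.3 equiv), −78 °C; aq. HCl quench at −78 °C
Reagents that add atoms: none
Why: Ivanov-type aldol with kinetic 1,2-addition of the acid dianion to the lithium-chelated α-alkoxide ketone (Cram chelate, attack anti to the C10 branch) sets C8 as in the target; the chelated chair transition state should give mainly 17S at C17, which is corrected in step 12.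

Step 9
Reactants: 20 dihydroxy acid
Product: 22 (2R)-triol acid with terminal alkyne: 20 with the C2 ketone reduced and the alkynyl SiMe3 removed, via silylalkyne triol acid 21 (not isolated)
Conditions: catecholborane (5 equiv), (S)-2-methyl-CBS-oxazaborolidine (0.5 equiv), PhMe, −40 → −20 °C; then K2CO3, MeOH, 23 °C
Reagents that add atoms: none
Why: Corey–Bakshi–Shibata reduction with the quaternary C1 as the large group gives 2R under reagent control (catecholborane only borylates the hydroxyls and the acid and spares alkene and alkyne), and the basic methanol work-up protodesilylates the alkyne.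

Step 10
Reactants: 22 (2R)-triol acid with terminal alkyne
Product: 23 2,9-diacetate of 22
Conditions: Ac2O, pyridine, DMAP (cat.), CH2Cl2, 23 °C; aq. NaHCO3 work-up
Reagents that add atoms: acetic anhydride, CC(=O)OC(C)=O
Why: DMAP-catalysed acetylation esterifies the two secondary alcohols, while the tertiary C8–OH is too hindered, the C12 oxygen is silylated, and the mixed anhydride of the acid is hydrolysed on work-up.

Step 11
Reactants: 23 2,9-diacetate of 22
Product: 25 macrocyclic diene acid (ten-membered ring; 6Z ring olefin; exocyclic C5=C16H2), via acyclic butadiene 24 (not isolated)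
Conditions: second-generation Grubbs catalyst RuCl2(=CHPh)(PCy3)(SIMes) (10 mol %), ethene (1 atm), PhMe (2 mM), 40 °C; then argon sparge, 80 °C
Reagents that add atoms: ethene, C=C
Why: Ethene-promoted ring-closing enyne metathesis: cross enyne metathesis gives the 2-substituted butadiene, whose vinyl terminus then closes onto the C8 vinyl group with loss of ethene; ring strain favours the cis ring olefin and the trans C2/C9 arms on ring A pre-organise the closure.

Step 12
Reactants: 25 macrocyclic diene acid
Product: 27 12-O-tert-butyldimethylsilyl ether of the target, via 17-epi lactone 26 (not isolated)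
Conditions: Pd2(dba)3 (5 mol %), bis[2-(diphenylphosphino)phenyl] ether (12 mol %), PhMe (5 mM), 60 °C; then DBU (1 equiv), 60 °C
Reagents that add atoms: none
Why: Proposed new method: intramolecular 1,4-hydroacyloxylation (hydrolactonization) of a medium-ring 2-substituted 1,3-diene, in which oxidative addition of the substrate's own CO2H to zerovalent palladium gives a palladium hydride that adds H to the exocyclic CH2 (C16, which becomes the methyl) to form a ring-constrained anti,anti π-allyl (C5–C6–C7), and the tethered carboxylate attacks C7 (5-exo, outer sphere) to forge the C7–O bond, the γ-lactone, the C7 stereocentre (allylic-strain-minimised, trans-fused, C6 anti to C9) and the endocyclic (Z)-trisubstituted C5=C6; C–O ionisation is reversible under zerovalent palladium so the trans-fused lactone is expected to be the thermodynamic sink, and DBU then equilibrates C17 by enolisation to the 17R epimer (methyl cis to the small C8–OH); the closest known reaction types are palladium-hydride hydroamination and hydroalkoxylation of 1,3-dienes and zerovalent-palladium/carboxylic-acid additions to allenes and alkynes through π-allyls, none shown for a free acid acting as hydride source and tethered nucleophile on a macrocyclic diene.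

Step 13
Reactants: 27 12-O-tert-butyldimethylsilyl ether of the target
Product: 28 target CNP0222085.1
Conditions: HF·pyridine, pyridine/THF, 0 → 23 °C
Reagents that add atoms: none
Why: Buffered fluoride cleavage of the secondary allylic silyl ether leaves the two acetates, the lactone, the tertiary alcohol and all stereocentres untouched.

**Compound list**
1 | 3-bromo-2H-pyran-2-one | O=C1OC=CC=C1Br | starting material
2 | 3-methyl-2H-pyran-2-one | CC1=CC=COC1=O | intermediate
3 | (S)-2-hydroxy-3,3-dimethylbutanoic acid | CC(C)(C)[C@H](O)C(=O)O | starting material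
4 | (Z)-1-bromoprop-1-ene | C/C=C\Br | starting material
5 | (Z)-prop-1-en-1-yllithium | C/C=C\[Li] | intermediate (not isolated)
6 | (2Z,5S)-5-hydroxy-6,6-dimethylhept-2-en-4-one | CC(C)(C)[C@H](O)C(=O)/C=C\C | intermediate
7 | (1R,4S,7R,8S)-8-[(2S)-2-hydroxy-3,3-dimethylbutanoyl]-4,7-dimethyl-2-oxabicyclo[2.2.2]oct-5-en-3-one (endo adduct; lactone carbonyl = C2, bridging oxygen on C12) | CC(C)(C)[C@H](O)C(=O)[C@H]1[C@@H](C)[C@H]2C=C[C@]1(C)C(=O)O2 | intermediate
8 | (1R,4S,7R,8S)-8-[(1R,2S)-1,2-dihydroxy-3,3-dimethylbutyl]-4,7-dimethyl-2-oxabicyclo[2.2.2]oct-5-en-3-one | CC(C)(C)[C@H](O)[C@H](O)[C@H]1[C@@H](C)[C@H]2C=C[C@]1(C)C(=O)O2 | intermediate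
9 | (4-bromobut-1-yn-1-yl)trimethylsilane | C[Si](C)(C)C#CCCBr | starting material
10 | [4-(trimethylsilyl)but-3-yn-1-yl]magnesium bromide | C[Si](C)(C)C#CCC[Mg]Br | intermediate (not isolated)
11 | keto triol: 8 with the lactone opened to the C2 ketone C(=O)CH2CH2C≡CSiMe3 and a free C12–OH; ring and diol centres as in 8 | CC(C)(C)[C@H](O)[C@H](O)[C@H]1[C@@H](C)[C@H](O)C=C[C@]1(C)C(=O)CCC#C[Si](C)(C)C | intermediate (not isolated)
12 | (1S,2S,5R,6R)-5-hydroxy-2,6-dimethyl-2-[5-(trimethylsilyl)pent-4-ynoyl]cyclohex-3-ene-1-carbaldehyde | O=C[C@H]1[C@@H](C)[C@H](O)C=C[C@]1(C)C(=O)CCC#C[Si](C)(C)C | intermediate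
13 | (1S,2S,5R,6R)-5-[(tert-butyldimethylsilyl)oxy]-2,6-dimethyl-2-[5-(trimethylsilyl)pent-4-ynoyl]cyclohex-3-ene-1-carbaldehyde | O=C[C@H]1[C@@H](C)[C@H](O[Si](C)(C)C(C)(C)C)C=C[C@]1(C)C(=O)CCC#C[Si](C)(C)C | intermediate
14 | methoxyallene (1-methoxypropa-1,2-diene) | COC=C=C | starting material
15 | 1-lithio-1-methoxypropa-1,2-diene | COC([Li])=C=C | intermediate (not isolated)
16 | allenyl carbinol: 13 in which CHO has become (R)-CH(OH)–C(OCH3)=C=CH2 | C=C=C(OC)[C@H](O)[C@H]1[C@@H](C)[C@H](O[Si](C)(C)C(C)(C)C)C=C[C@]1(C)C(=O)CCC#C[Si](C)(C)C | intermediate (not isolated)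
17 | hydroxy enone: 13 in which CHO has become (R)-CH(OH)–C(=O)–CH=CH2 (9R) | C=CC(=O)[C@H](O)[C@H]1[C@@H](C)[C@H](O[Si](C)(C)C(C)(C)C)C=C[C@]1(C)C(=O)CCC#C[Si](C)(C)C | intermediate
18 | propanoic acid | CCC(=O)O | starting material
19 | dilithium prop-1-ene-1,1-diolate (propanoic acid dianion) | CC=C(O[Li])O[Li] | intermediate (not isolated)
20 | dihydroxy acid: 17 with C8 converted into C(OH)(CH=CH2)–CH(CH3)–CO2H; C8 arranged as in the target, 9R, 17S (17-epi) | OC(=O)[C@@H](C)[C@](O)(C=C)[C@H](O)[C@H]1[C@@H](C)[C@H](O[Si](C)(C)C(C)(C)C)C=C[C@]1(C)C(=O)CCC#C[Si](C)(C)C | intermediate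
21 | silylalkyne triol acid: 20 with the C2 ketone reduced to the (2R)-alcohol | OC(=O)[C@@H](C)[C@](O)(C=C)[C@H](O)[C@H]1[C@@H](C)[C@H](O[Si](C)(C)C(C)(C)C)C=C[C@]1(C)[C@H](O)CCC#C[Si](C)(C)C | intermediate (not isolated)
22 | (2R)-triol acid with terminal alkyne: 21 without the alkynyl SiMe3 | OC(=O)[C@@H](C)[C@](O)(C=C)[C@H](O)[C@H]1[C@@H](C)[C@H](O[Si](C)(C)C(C)(C)C)C=C[C@]1(C)[C@H](O)CCC#C | intermediate
23 | 2,9-diacetate of 22 (C8–OH and CO2H free) | OC(=O)[C@@H](C)[C@](O)(C=C)[C@H](OC(C)=O)[C@H]1[C@@H](C)[C@H](O[Si](C)(C)C(C)(C)C)C=C[C@]1(C)[C@H](OC(C)=O)CCC#C | intermediate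
24 | acyclic butadiene: 23 in which C≡CH has become C(=CH2)–CH=CH2 | OC(=O)[C@@H](C)[C@](O)(C=C)[C@H](OC(C)=O)[C@H]1[C@@H](C)[C@H](O[Si](C)(C)C(C)(C)C)C=C[C@]1(C)[C@H](OC(C)=O)CCC(=C)C=C | intermediate (not isolated)
25 | macrocyclic diene acid: bicyclo[8.4.0] core, (6Z)-C6=C7 in the ring, exocyclic C5=C16H2, C8 bearing OH and CH(CH3)CO2H (17S), 2,9-diacetate, 12-OTBS | CC(=O)O[C@@H]1[C@H]2[C@@H](C)[C@H](O[Si](C)(C)C(C)(C)C)C=C[C@]2(C)[C@H](OC(C)=O)CCC(=C)/C=C\[C@@]1(O)[C@H](C)C(=O)O | intermediate
26 | 17-epi lactone: 12-O-TBS target with 17S configuration | CC(=O)O[C@@H]1[C@H]2[C@@H](C)[C@H](O[Si](C)(C)C(C)(C)C)C=C[C@]2(C)[C@H](OC(C)=O)CC/C(C)=C\[C@@H]2OC(=O)[C@@H](C)[C@]21O | intermediate (not isolated)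
27 | 12-O-tert-butyldimethylsilyl ether of the target (all centres as in the target) | CC(=O)O[C@@H]1[C@H]2[C@@H](C)[C@H](O[Si](C)(C)C(C)(C)C)C=C[C@]2(C)[C@H](OC(C)=O)CC/C(C)=C\[C@@H]2OC(=O)[C@H](C)[C@]21O | intermediate
28 | CNP0222085.1: (1S,2R,5Z,7S,8S,9R,10S,11R,12R,17R)-2,9-diacetoxy-8,12-dihydroxybriara-5,13-dien-19,7-olide | CC(=O)O[C@@H]1[C@H]2[C@@H](C)[C@H](O)C=C[C@]2(C)[C@H](OC(C)=O)CC/C(C)=C\[C@@H]2OC(=O)[C@H](C)[C@]21O | target

**Totals**
Total step count: 13.
Longest linear sequence: 12 steps (step 1, then steps 3–13; the branch through step 2 is equally long).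

**Three steps most likely to fail, with fallbacks**

Step 12 (the proposed hydrolactonization). Risks are ionisation of the tertiary dienyl C8–OH, attack at C5, or the wrong ring fusion at C7. The fallback uses known chemistry and sets out from 25. Iodolactonization (iodine, NaHCO3, MeCN, 0 °C) engages the diene acid in the conjugate sense, with the carboxylate on C7 and iodine on C16, to give the allylic iodide 16-iodo derivative of 26 F4 (its 1,2-addition isomer converges). Radical deiodination (Bu3SnH, AIBN, PhH, 60 °C) through the ring-constrained allyl radical places hydrogen on C16. This comes back to the route at 26, which the DBU stage of step 12 turns into 27.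

Step 11 (ten-membered ring by enyne metathesis). Risks are oligomerisation or failure of the hindered C8 vinyl group to engage. The fallback sets out from 23. Markovnikov hydroiodination of the terminal alkyne (NaI, Me3SiCl, H2O, MeCN, 0 °C) gives the 2-iodoalkene, 23 in which C≡CH has become C(I)=CH2 F3. An intramolecular Heck macrocyclization (Pd(OAc)2, P(o-tol)3, Ag2CO3, MeCN, 70 °C, 2 mM) then bonds this carbon to the terminal carbon of the C8 vinyl group, and β-hydride elimination gives the same ring diene. This comes back at 25; a 6E isomer would converge in step 12 through the common π-allyl.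

Step 3 (pyrone Diels–Alder reaction). Risks are low reactivity of 2 toward a Z-β-substituted dienophile, Z→E isomerisation of 6, or loss of CO2 from the adduct. The fallback sets out from 6. Commercial 3,5-dibromo-2H-pyran-2-one is methylated selectively at C3 (MeZnCl, Pd(PPh3)4, THF) to the much more reactive 5-bromo-3-methyl-2H-pyran-2-one F1. Thermal cycloaddition with 6 (PhMe, 90 °C) gives the 6-bromo derivative of 7 F2, with the same regio-, endo- and facial selectivity. Hydrodebromination of the vinyl bromide (Bu3SnH, AIBN, PhH, 80 °C) comes back at 7.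

**Further compounds**
F1 | step 3 | 5-bromo-3-methyl-2H-pyran-2-one | CC1=CC(Br)=COC1=O
F2 | step 3 | 6-bromo derivative of 7 (vinyl bromide on the olefinic carbon next to the O-bearing bridgehead; all centres arranged as in 7) | CC(C)(C)[C@H](O)C(=O)[C@H]1[C@@H](C)[C@H]2C(Br)=C[C@]1(C)C(=O)O2
F3 | step 11 | 2-iodoalkene: 23 in which C≡CH has become C(I)=CH2 | OC(=O)[C@@H](C)[C@](O)(C=C)[C@H](OC(C)=O)[C@H]1[C@@H](C)[C@H](O[Si](C)(C)C(C)(C)C)C=C[C@]1(C)[C@H](OC(C)=O)CCC(I)=C
F4 | step 12 | 16-iodo derivative of 26 (allylic iodide; C4 and C7 cis on C5=C6) | CC(=O)O[C@@H]1[C@H]2[C@@H](C)[C@H](O[Si](C)(C)C(C)(C)C)C=C[C@]2(C)[C@H](OC(C)=O)CC/C(CI)=C\[C@@H]2OC(=O)[C@@H](C)[C@]21O
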